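## Retrosynthetic overview

- The strategy rests on the C3 carbinol next to the Z-configured C4(C15-methyl)=C5 olefin in the ten-membered carbocycle C1–C10. This allylic-alcohol unit is what a reductive coupling of a C3 aldehyde with the central carbon (C4) of a C6–C5H=C4=C15H2 allene gives, so the carbocycle is closed at C3–C4.
- The allene aldehyde 33 is built from an Evans syn-aldol (C6, C7 and the alkyne), a 1,3-anti reduction (C8), a Felkin Mukaiyama aldol (C9), a Crabbé homologation (C15) and an aldol–elimination (C1=C10).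
- After ring closure: C8 epoxyangelate, C9 acetate, global desilylation, C6/C12 oxidative lactonization and C3–OH-directed epoxidation of C4=C5.
- Ring order: ten-membered carbocycle (step 20), γ-lactone (step 29), C4–C5 oxirane (step 30). The side-chain oxirane is made separately (step 23).

Key step: step 20

Remark: carbon numbers are those of the germacrane skeleton (C1–C10 ring, C11–C13 lactone, C14 ester carbon, C15 methyl). C9 is carried as a triethylsilyl ether through the nickel step, because an acetate there is an allylic ester next to the acrylate that Ni(0) could ionise. tert-Butyldimethylsilane is used as the reductant, so that C3 stays protected until the global desilylation.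

## Route

Step 1
Reactants: 1 2-methylprop-2-en-1-ol; 2 carbon dioxide
Product: 3 3-(hydroxymethyl)but-3-enoic acid
Conditions: n-BuLi (2.2 equiv), TMEDA, Et2O/hexane, 0 °C to rt; CO2, −78 °C; cold dil. HCl to pH 5, crude used
Reagents that add atoms: none
Why: The O,C-dilithio derivative of methallyl alcohol is a symmetrical 2-substituted allyl anion that is carboxylated at carbon by CO2 (allyllithium carboxylation), which brings in C7, C8, C11, C12 and C13 together.

Step 2
Reactants: 3 3-(hydroxymethyl)but-3-enoic acid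
Product: 5 3-(tert-butyldimethylsilyloxymethyl)but-3-enoic acid, via bis-silyl ester 4 (not isolated)
Conditions: TBSCl (2.4 equiv), imidazole, DMF, rt; then MeOH/H2O, AcOH (cat.), rt
Reagents that add atoms: tert-butyldimethylsilyl chloride, CC(C)(C)[Si](C)(C)Cl
Why: Silylation of both oxygens followed by selective hydrolysis of the labile silyl ester leaves the primary TBS ether (protecting-group chemistry).

Step 3
Reactants: 5 3-(tert-butyldimethylsilyloxymethyl)but-3-enoic acid; 6 (S)-4-benzyl-1,3-oxazolidin-2-one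
Product: 8 (S)-4-benzyl-3-[3-(tert-butyldimethylsilyloxymethyl)but-3-enoyl]-1,3-oxazolidin-2-one, via mixed pivalic anhydride 7 (not isolated)
Conditions: PivCl, Et3N, THF, −20 °C; then 6, LiCl, −20 °C to rt
Reagents that add atoms: none
Why: N-Acylation of the oxazolidinone through the mixed anhydride with LiCl/Et3N needs no strong base, so the 1,1-disubstituted double bond is not moved into conjugation.

Step 4
Reactants: 8 acyl oxazolidinone; 9 3-(trimethylsilyl)prop-2-ynal
Product: 10 syn-aldol imide (C8 imide, C7 carrying the 3-silyloxyprop-1-en-2-yl group, C6 propargylic alcohol, C5≡C4–SiMe3)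
Conditions: Bu2BOTf, i-Pr2NEt, CH2Cl2, −78 °C; 9, −78 to 0 °C; pH 7 buffer, MeOH, H2O2
Reagents that add atoms: none
Why: Evans syn-aldol reaction: the Z-boron enolate from soft enolisation reacts at the α-carbon C7 through a chair transition state in which the benzyl group of the (S)-auxiliary blocks one enolate face, which sets C6 and C7 syn with the configurations of the target.

Step 5
Reactants: 10 syn-aldol imide
Product: 11 Weinreb amide (N-methoxy-N-methyl amide at C8)
Conditions: MeONHMe·HCl, AlMe3, CH2Cl2/THF, −10 to 0 °C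
Reagents that add atoms: N,O-dimethylhydroxylamine hydrochloride, CNOC.Cl
Why: Aluminium-amide transamination of the aldol imide, helped by the free β-hydroxyl, gives the Weinreb amide and returns the auxiliary without epimerising C7.

Step 6
Reactants: 12 4-methoxybenzyl alcohol; 13 tributyl(iodomethyl)stannane
Product: 14 tributyl[(4-methoxybenzyloxy)methyl]stannane
Conditions: NaH, THF/DMF, 0 °C to rt
Reagents that add atoms: none
Why: Williamson ether synthesis of the alkoxide with the primary iodide gives the α-alkoxy stannane.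

Step 7
Reactants: 11 Weinreb amide; 14 tributyl[(4-methoxybenzyloxy)methyl]stannane
Product: 16 β-hydroxy ketone (C9H2–OPMB, C8 ketone, C6 hydroxyl), via [(4-methoxybenzyloxy)methyl]lithium 15 (not isolated)
Conditions: 14 (3 equiv), n-BuLi, THF, −78 °C; then 11, −78 to −40 °C; aq. NH4Cl
Reagents that add atoms: none
Why: Tin–lithium exchange gives the α-alkoxymethyllithium, which deprotonates the C6 hydroxyl and then adds once to the Weinreb amide (stable chelated tetrahedral intermediate) to give the ketone with C9 in place.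

Step 8
Reactants: 16 β-hydroxy ketone
Product: 17 6,8-anti diol (C6 and C8 hydroxyls, C9H2–OPMB)
Conditions: Me4NBH(OAc)3, MeCN/AcOH, −30 °C
Reagents that add atoms: none
Why: Evans–Saksena reduction: the acetoxyborohydride bound to the C6 oxygen delivers hydride intramolecularly through a chair transition state, which sets C8 1,3-anti to C6.

Step 9
Reactants: 17 6,8-anti diol
Product: 18 C8/C9 p-methoxybenzylidene acetal with free C6 hydroxyl (acetal carbon as a mixture of epimers)
Conditions: DDQ (1.2 equiv), 4 Å MS, CH2Cl2, 0 °C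
Reagents that add atoms: none
Why: DDQ oxidative acetalisation: the PMB ether is oxidised to an oxocarbenium ion that is trapped by the neighbouring C8 hydroxyl as a five-membered acetal, which protects O8/O9 and leaves only C6–OH free.

Step 10
Reactants: 18 acetal alcohol
Product: 19 C6 tert-butyldimethylsilyl ether
Conditions: TBSOTf, 2,6-lutidine, CH2Cl2, −78 °C
Reagents that add atoms: tert-butyldimethylsilyl triflate, CC(C)(C)[Si](C)(C)OS(=O)(=O)C(F)(F)F
Why: Silylation of the hindered propargylic alcohol with the silyl triflate and a non-nucleophilic base leaves the acetal intact.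

Step 11
Reactants: 19 silylalkyne
Product: 20 terminal alkyne
Conditions: K2CO3 (cat.), MeOH, rt
Reagents that add atoms: none
Why: Methanolysis cleaves the C(sp)–SiMe3 bond selectively; TBS ethers and the acetal are stable to methoxide.

Step 12
Reactants: 20 terminal alkyne; 21 formaldehyde (as paraformaldehyde)
Product: 22 terminal allene (C6–C5H=C4=C15H2)
Conditions: (CH2O)n, CuI, Cy2NH, 1,4-dioxane, 100 °C
Reagents that add atoms: none
Why: Crabbé homologation: the Mannich base of alkyne, formaldehyde and dicyclohexylamine undergoes copper-mediated 1,5-hydride transfer with loss of the imine, which gives the allene with C15 from formaldehyde and does not touch C6.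

Step 13
Reactants: 22 allene acetal
Product: 23 primary C9 alcohol with C8 PMB ether
Conditions: DIBAL-H (3 equiv), CH2Cl2, −78 to −10 °C; Rochelle salt
Reagents that add atoms: none
Why: Regioselective reductive opening of the p-methoxybenzylidene acetal: DIBAL-H binds the less hindered primary oxygen and cleaves its C–O bond, so the PMB group stays on O8.

Step 14
Reactants: 23 primary alcohol
Product: 24 C9 aldehyde (α-PMB-oxy aldehyde)
Conditions: Dess–Martin periodinane, NaHCO3, CH2Cl2, 0 °C to rt; used at once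
Reagents that add atoms: none
Why: Dess–Martin oxidation under buffered conditions gives the α-alkoxy aldehyde without epimerising C8.

Step 15
Reactants: 24 C9 aldehyde; 25 tert-butyl[(1-methoxyethenyl)oxy]dimethylsilane
Product: 26 methyl β-hydroxy ester (C9 carbinol, 8,9-anti)
Conditions: 24 and 25 premixed, BF3·OEt2, CH2Cl2, −78 °C; aq. NaHCO3
Reagents that add atoms: none
Why: Mukaiyama aldol addition under monodentate BF3 activation goes through the Felkin–Anh (non-chelate) transition state with the C8–O bond anti to the incoming ketene acetal, which sets C9 anti to C8.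

Step 16
Reactants: 26 β-hydroxy ester
Product: 27 C9 triethylsilyl ether
Conditions: TESCl, imidazole, DMF, 0 °C
Reagents that add atoms: chlorotriethylsilane, CC[Si](Cl)(CC)CC
Why: Silylation gives a C9 ether that cannot be ionised by Ni(0) and that can later be removed in the presence of TBS ethers.

Step 17
Reactants: 28 methyl 3,3-dimethoxypropanoate
Product: 29 3,3-dimethoxypropanal
Conditions: DIBAL-H (1.05 equiv), CH2Cl2, −78 °C; used crude
Reagents that add atoms: none
Why: Partial reduction of the ester stops at the aluminium hemiacetal at −78 °C and gives the aldehyde on work-up.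

Step 18
Reactants: 27 C9 TES ether ester; 29 3,3-dimethoxypropanal
Product: 32 enoate with C3 dimethyl acetal (C1=C10 with C2 cis to C9), via aldol adduct 30 (not isolated), via C1 mesylate 31 (not isolated)
Conditions: LDA, THF, −78 °C; 29; MsCl, −78 to 0 °C; DBU, 0 °C to rt
Reagents that add atoms: none
Why: Aldol addition of the ester enolate, O-mesylation of the aldolate and E1cB elimination (aldol condensation) give the trisubstituted enoate; the isomer with C2 cis to C9 and trans to the ester should prevail because it avoids allylic strain with the in-plane ester, and the C9 silyloxy group is too poor a leaving group to compete.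

Step 19
Reactants: 32 enoate acetal
Product: 33 allene aldehyde (C3 aldehyde, C9 OTES, C8 OPMB, C6 and C12 OTBS)
Conditions: TESOTf, 2,4,6-collidine, CH2Cl2, 0 °C; then H2O
Reagents that add atoms: water, O
Why: Silyl triflate/collidine acetal cleavage turns the dimethyl acetal into a collidinium salt that water hydrolyses near neutral pH, so the β,γ-unsaturated aldehyde is released without acid or base that could move the C1=C10 double bond.

Step 20
Reactants: 33 allene aldehyde
Product: 34 ten-membered Z,Z-diene with C3 OTBS and C4 methyl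
Conditions: Ni(cod)2 (30 mol %), IPr (free carbene, 30 mol %), t-BuMe2SiH (5 equiv), THF, rt, syringe-pump addition of 33 (final 0.002 M)
Reagents that add atoms: tert-butyldimethylsilane, C[SiH](C)C(C)(C)C
Why: Proposed new method: Ni(0)–IPr binds the aldehyde and the terminal C4=C15 π bond of the allene, oxidative cyclisation forms C3–C4 and an oxanickelacycle with nickel on C15, σ-bond metathesis of Ni–O with the silane gives the C3 silyl ether and a nickel hydride, and C–H reductive elimination turns C15 into the methyl group. The closest known reaction is the intermolecular nickel/NHC-catalysed coupling of allenes, aldehydes and silanes to Z-allylic silyl ethers, and nickel/NHC/silane macrocyclisations of alkynals show that the manifold works at high dilution; the ten-membered intramolecular allene version is not known. The carbocycle closes by C–C bond formation in an endo mode, with the former allene bond C4=C5 becoming the ring olefin; C3 must bond to C4 in the plane of the C5 substituents and the tether delivers it from the C6 side, so C3 and C6 end cis, which is also the geometry of the intermolecular reaction. The new C3 centre is set by the substrate: the C3–O bond lies in the plane of the forming olefin, C6 turns its hydrogen towards the incoming carbonyl (allylic strain), and C7 and therefore C2 lie on the face opposite the C6 silyloxy group, which corresponds to (3R); a chiral NHC is held in reserve to reinforce this. The step needs reaction of the allene/aldehyde pair in preference to the acrylate and the C11=C13 alkene, coupling at the central allene carbon with hydride to C15, and no enolisation of the aldehyde: both other alkenes are too hindered for the Ni–IPr fragment, C9 carries a silyl ether in place of an ionisable acetate, and the base-free catalyst with slow addition keeps the free aldehyde concentration low.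

Step 21
Reactants: 34 macrocycle
Product: 35 C8 alcohol
Conditions: DDQ, CH2Cl2/pH 7 buffer, 0 °C
Reagents that add atoms: none
Why: Oxidative cleavage of the PMB ether with DDQ in wet dichloromethane leaves silyl ethers, the ester and the olefins.

Step 22
Reactants: 36 angelic acid
Product: 37 (Z)-2-methylbut-2-en-1-ol
Conditions: LiAlH4, Et2O, 0 °C
Reagents that add atoms: none
Why: Hydride reduction of the acid to the allylic alcohol keeps the Z double bond.

Step 23
Reactants: 37 (Z)-2-methylbut-2-en-1-ol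
Product: 38 [(2R,3S)-2,3-dimethyloxiran-2-yl]methanol
Conditions: Ti(Oi-Pr)4 (cat.), D-(−)-diisopropyl tartrate, t-BuOOH, 4 Å MS, CH2Cl2, −20 °C
Reagents that add atoms: tert-butyl hydroperoxide, CC(C)(C)OO
Why: Sharpless asymmetric epoxidation: the D-(−)-tartrate complex delivers oxygen to the face that gives the (2R,3S)-epoxy alcohol, and syn addition keeps the hydroxymethyl group and the C3 methyl cis.

Step 24
Reactants: 38 epoxy alcohol
Product: 39 (2S,3S)-2,3-dimethyloxirane-2-carboxylic acid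
Conditions: RuCl3·xH2O (cat.), NaIO4, CCl4/MeCN/H2O, 0 °C to rt
Reagents that add atoms: sodium periodate, [Na+].[O-]I(=O)(=O)=O; water, O
Why: Ruthenium tetroxide oxidation takes the primary alcohol to the acid without opening the epoxide; the C2 descriptor changes only because the CIP priorities change.

Step 25
Reactants: 35 C8 alcohol; 39 (2S,3S)-2,3-dimethyloxirane-2-carboxylic acid
Product: 41 C8 epoxyangelate, via mixed trichlorobenzoic anhydride 40 (not isolated)
Conditions: 39, 2,4,6-trichlorobenzoyl chloride, Et3N, THF, rt; then 35, DMAP, toluene, rt to 40 °C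
Reagents that add atoms: none
Why: Yamaguchi esterification: DMAP attacks the mixed anhydride at the epoxy-acyl carbonyl and the acylpyridinium acylates the hindered C8 hydroxyl; no migratable acyl group sits on C9 at this stage.

Step 26
Reactants: 41 C8 epoxyangelate
Product: 42 C9 alcohol
Conditions: PPTS (cat.), MeOH/CH2Cl2, 0 °C
Reagents that add atoms: none
Why: Acid-catalysed methanolysis removes the triethylsilyl ether much faster than the TBS ethers, so only C9–OH is freed.

Step 27
Reactants: 42 C9 alcohol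
Product: 43 C9 acetate
Conditions: Ac2O, pyridine, DMAP (cat.), CH2Cl2, 0 °C to rt
Reagents that add atoms: acetic anhydride, CC(=O)OC(C)=O
Why: Acetylation of the only free hydroxyl; the hindered epoxy ester on C8 is not prone to migrate.

Step 28
Reactants: 43 C9 acetate
Product: 44 triol (C3, C6 and C12 hydroxyls)
Conditions: HF·pyridine, pyridine, THF, 0 °C to rt
Reagents that add atoms: none
Why: Buffered hydrogen fluoride cleaves the three TBS ethers and leaves the acetate, the epoxy ester and the methyl ester.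

Step 29
Reactants: 44 triol
Product: 46 α-methylene-γ-butyrolactone with C4=C5 olefin and free C3 hydroxyl, via lactol 45 (not isolated)
Conditions: TEMPO (cat.), PhI(OAc)2 (2.5 equiv), CH2Cl2, rt
Reagents that add atoms: none
Why: TEMPO/PhI(OAc)2 oxidative lactonisation: the oxoammonium salt oxidises the primary allylic C12 alcohol selectively, C6–OH traps the aldehyde as the five-membered lactol (5-exo closure, ring fusion fixed by C6/C7), and a second oxidation gives the lactone.

Step 30
Reactants: 46 lactone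
Product: 47 target CNP0301544.1
Conditions: mCPBA, NaHCO3, CH2Cl2, 0 °C
Reagents that add atoms: 3-chloroperbenzoic acid, OOC(=O)c1cccc(Cl)c1
Why: Hydroxyl-directed (Henbest) peracid epoxidation: allylic strain keeps H3 and H6 in the olefin plane so that the C3 hydroxyl and O6 lie on the outer face of the Z olefin, the hydrogen-bonded peracid attacks that face to give the threo (4S,5R) epoxide, and the electron-poor acrylate and methylene lactone do not react.

## Compound list

1 | 2-methylprop-2-en-1-ol | C=C(C)CO | starting material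
2 | carbon dioxide | O=C=O | starting material
3 | 3-(hydroxymethyl)but-3-enoic acid | C=C(CO)CC(=O)O | intermediate
4 | tert-butyldimethylsilyl 3-(tert-butyldimethylsilyloxymethyl)but-3-enoate | C=C(CO[Si](C)(C)C(C)(C)C)CC(=O)O[Si](C)(C)C(C)(C)C | intermediate (not isolated)
5 | 3-(tert-butyldimethylsilyloxymethyl)but-3-enoic acid | C=C(CO[Si](C)(C)C(C)(C)C)CC(=O)O | intermediate
6 | (S)-4-benzyl-1,3-oxazolidin-2-one | O=C1N[C@@H](Cc2ccccc2)CO1 | starting material
7 | mixed anhydride of 5 with pivalic acid | C=C(CO[Si](C)(C)C(C)(C)C)CC(=O)OC(=O)C(C)(C)C | intermediate (not isolated)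
8 | (S)-4-benzyl-3-[3-(tert-butyldimethylsilyloxymethyl)but-3-enoyl]-1,3-oxazolidin-2-one | C=C(CO[Si](C)(C)C(C)(C)C)CC(=O)N1[C@@H](Cc2ccccc2)COC1=O | intermediate
9 | 3-(trimethylsilyl)prop-2-ynal | C[Si](C)(C)C#CC=O | starting material
10 | syn-aldol imide: C8 acyl oxazolidinone, C7 with 3-(TBS-oxy)prop-1-en-2-yl, C6 OH, C5≡C4–SiMe3; 6,7-syn, C6/C7 as in the target | O=C(N1[C@@H](Cc2ccccc2)COC1=O)[C@@H](C(=C)CO[Si](C)(C)C(C)(C)C)[C@H](O)C#C[Si](C)(C)C | intermediate
11 | Weinreb amide of the aldol (N-methoxy-N-methyl amide at C8) | CON(C)C(=O)[C@@H](C(=C)CO[Si](C)(C)C(C)(C)C)[C@H](O)C#C[Si](C)(C)C | intermediate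
12 | 4-methoxybenzyl alcohol | COc1ccc(CO)cc1 | starting material
13 | tributyl(iodomethyl)stannane | CCCC[Sn](CCCC)(CCCC)CI | starting material
14 | tributyl[(4-methoxybenzyloxy)methyl]stannane | CCCC[Sn](CCCC)(CCCC)COCc1ccc(OC)cc1 | intermediate
15 | [(4-methoxybenzyloxy)methyl]lithium | [Li]COCc1ccc(OC)cc1 | intermediate (not isolated)
16 | β-hydroxy ketone: C9H2–OPMB, C8 ketone, C6 OH | COc1ccc(COCC(=O)[C@@H](C(=C)CO[Si](C)(C)C(C)(C)C)[C@H](O)C#C[Si](C)(C)C)cc1 | intermediate
17 | 6,8-anti diol, C6–C8 as in the target | COc1ccc(COC[C@@H](O)[C@@H](C(=C)CO[Si](C)(C)C(C)(C)C)[C@H](O)C#C[Si](C)(C)C)cc1 | intermediate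
18 | C8/C9 p-methoxybenzylidene acetal, free C6 OH (acetal carbon epimers) | COc1ccc(C2OC[C@@H](O2)[C@@H](C(=C)CO[Si](C)(C)C(C)(C)C)[C@H](O)C#C[Si](C)(C)C)cc1 | intermediate
19 | C6 TBS ether of 18 | COc1ccc(C2OC[C@@H](O2)[C@@H](C(=C)CO[Si](C)(C)C(C)(C)C)[C@H](O[Si](C)(C)C(C)(C)C)C#C[Si](C)(C)C)cc1 | intermediate
20 | terminal alkyne | COc1ccc(C2OC[C@@H](O2)[C@@H](C(=C)CO[Si](C)(C)C(C)(C)C)[C@H](O[Si](C)(C)C(C)(C)C)C#C)cc1 | intermediate
21 | formaldehyde (as paraformaldehyde) | C=O | starting material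
22 | terminal allene C6–C5H=C4=C15H2 with C8/C9 acetal | COc1ccc(C2OC[C@@H](O2)[C@@H](C(=C)CO[Si](C)(C)C(C)(C)C)[C@H](O[Si](C)(C)C(C)(C)C)C=C=C)cc1 | intermediate
23 | C9 primary alcohol, C8 OPMB, C6 and C12 OTBS, allene | OC[C@@H](OCc1ccc(OC)cc1)[C@@H](C(=C)CO[Si](C)(C)C(C)(C)C)[C@H](O[Si](C)(C)C(C)(C)C)C=C=C | intermediate
24 | C9 aldehyde | O=C[C@@H](OCc1ccc(OC)cc1)[C@@H](C(=C)CO[Si](C)(C)C(C)(C)C)[C@H](O[Si](C)(C)C(C)(C)C)C=C=C | intermediate
25 | tert-butyl[(1-methoxyethenyl)oxy]dimethylsilane | C=C(OC)O[Si](C)(C)C(C)(C)C | starting material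
26 | methyl ester with C9 OH, 8,9-anti, C6–C9 as in the target | COC(=O)C[C@@H](O)[C@@H](OCc1ccc(OC)cc1)[C@@H](C(=C)CO[Si](C)(C)C(C)(C)C)[C@H](O[Si](C)(C)C(C)(C)C)C=C=C | intermediate
27 | C9 triethylsilyl ether of 26 | COC(=O)C[C@@H](O[Si](CC)(CC)CC)[C@@H](OCc1ccc(OC)cc1)[C@@H](C(=C)CO[Si](C)(C)C(C)(C)C)[C@H](O[Si](C)(C)C(C)(C)C)C=C=C | intermediate
28 | methyl 3,3-dimethoxypropanoate | COC(=O)CC(OC)OC | starting material
29 | 3,3-dimethoxypropanal | COC(OC)CC=O | intermediate
30 | aldol adduct (C1 carbinol, C10/C1 diastereomers) | COC(=O)C(C(O)CC(OC)OC)[C@@H](O[Si](CC)(CC)CC)[C@@H](OCc1ccc(OC)cc1)[C@@H](C(=C)CO[Si](C)(C)C(C)(C)C)[C@H](O[Si](C)(C)C(C)(C)C)C=C=C | intermediate (not isolated)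
31 | C1 mesylate of 30 | COC(=O)C(C(CC(OC)OC)OS(C)(=O)=O)[C@@H](O[Si](CC)(CC)CC)[C@@H](OCc1ccc(OC)cc1)[C@@H](C(=C)CO[Si](C)(C)C(C)(C)C)[C@H](O[Si](C)(C)C(C)(C)C)C=C=C | intermediate (not isolated)
32 | enoate with C3 dimethyl acetal, C1=C10 with C2 cis to C9 | COC(OC)C/C=C(C(=O)OC)\[C@@H](O[Si](CC)(CC)CC)[C@@H](OCc1ccc(OC)cc1)[C@@H](C(=C)CO[Si](C)(C)C(C)(C)C)[C@H](O[Si](C)(C)C(C)(C)C)C=C=C | intermediate
33 | allene aldehyde (key-step precursor) | O=CC/C=C(C(=O)OC)\[C@@H](O[Si](CC)(CC)CC)[C@@H](OCc1ccc(OC)cc1)[C@@H](C(=C)CO[Si](C)(C)C(C)(C)C)[C@H](O[Si](C)(C)C(C)(C)C)C=C=C | intermediate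
34 | ten-membered Z,Z-diene, (3R) C3 OTBS, C4 methyl, C9 OTES, C8 OPMB, C6 and C12 OTBS | CC(C)(C)[Si](C)(C)O[C@H]1[C@H](C(=C)CO[Si](C)(C)C(C)(C)C)[C@H](OCc2ccc(OC)cc2)[C@H](O[Si](CC)(CC)CC)/C(C(=O)OC)=C\C[C@@H](O[Si](C)(C)C(C)(C)C)/C(C)=C\1 | intermediate
35 | macrocyclic C8 alcohol | CC(C)(C)[Si](C)(C)O[C@H]1[C@H](C(=C)CO[Si](C)(C)C(C)(C)C)[C@H](O)[C@H](O[Si](CC)(CC)CC)/C(C(=O)OC)=C\C[C@@H](O[Si](C)(C)C(C)(C)C)/C(C)=C\1 | intermediate
36 | angelic acid, (Z)-2-methylbut-2-enoic acid | C/C=C(/C)C(=O)O | starting material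
37 | (Z)-2-methylbut-2-en-1-ol | C/C=C(/C)CO | intermediate
38 | [(2R,3S)-2,3-dimethyloxiran-2-yl]methanol | OC[C@@]1(C)O[C@H]1C | intermediate
39 | (2S,3S)-2,3-dimethyloxirane-2-carboxylic acid | OC(=O)[C@@]1(C)O[C@H]1C | intermediate
40 | mixed anhydride of 39 with 2,4,6-trichlorobenzoic acid | O=C(OC(=O)[C@@]1(C)O[C@H]1C)c1c(Cl)cc(Cl)cc1Cl | intermediate (not isolated)
41 | macrocycle with C8 (2S,3S)-epoxyangelate, C9 OTES, three TBS ethers | CC(C)(C)[Si](C)(C)O[C@H]1[C@H](C(=C)CO[Si](C)(C)C(C)(C)C)[C@H](OC(=O)[C@@]2(C)O[C@H]2C)[C@H](O[Si](CC)(CC)CC)/C(C(=O)OC)=C\C[C@@H](O[Si](C)(C)C(C)(C)C)/C(C)=C\1 | intermediate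
42 | C9 alcohol | CC(C)(C)[Si](C)(C)O[C@H]1[C@H](C(=C)CO[Si](C)(C)C(C)(C)C)[C@H](OC(=O)[C@@]2(C)O[C@H]2C)[C@H](O)/C(C(=O)OC)=C\C[C@@H](O[Si](C)(C)C(C)(C)C)/C(C)=C\1 | intermediate
43 | C9 acetate | CC(C)(C)[Si](C)(C)O[C@H]1[C@H](C(=C)CO[Si](C)(C)C(C)(C)C)[C@H](OC(=O)[C@@]2(C)O[C@H]2C)[C@H](OC(C)=O)/C(C(=O)OC)=C\C[C@@H](O[Si](C)(C)C(C)(C)C)/C(C)=C\1 | intermediate
44 | triol (C3, C6, C12 OH) | O[C@H]1[C@H](C(=C)CO)[C@H](OC(=O)[C@@]2(C)O[C@H]2C)[C@H](OC(C)=O)/C(C(=O)OC)=C\C[C@@H](O)/C(C)=C\1 | intermediate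
45 | lactol (C12 hemiacetal with O6) | C=C1C(O)O[C@H]2[C@H]1[C@H](OC(=O)[C@@]1(C)O[C@H]1C)[C@H](OC(C)=O)/C(C(=O)OC)=C\C[C@@H](O)/C(C)=C\2 | intermediate (not isolated)
46 | 6,12-lactone with C4=C5 Z olefin and C3 OH | C=C1C(=O)O[C@H]2[C@H]1[C@H](OC(=O)[C@@]1(C)O[C@H]1C)[C@H](OC(C)=O)/C(C(=O)OC)=C\C[C@@H](O)/C(C)=C\2 | intermediate
47 | CNP0301544.1 | C=C1C(=O)O[C@H]2[C@H]1[C@H](OC(=O)[C@@]1(C)O[C@H]1C)[C@H](OC(C)=O)/C(C(=O)OC)=C\C[C@@H](O)[C@]1(C)O[C@H]21 | target

## Step count and risks

Total step count: 30. Longest linear sequence: 25 steps (1–5, 7–16, 18–21, 25–30).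

**Step 20 (key step).** Ring closure may lose to oligomerisation, to nickel-hydride reduction or enolisation of the aldehyde, to coupling through the internal allene π bond, or to poor facial control at C3.

Fallback (known chemistry): an intramolecular Nozaki–Hiyama–Kishi closure of the same C3–C4 bond. It sets out from 18 and returns at 34.
- Methyllithium cleaves the C–Si bond of the silylalkyne and the acetylide is methylated with MeI to give the but-2-ynyl alcohol F1.
- Red-Al then iodine (hydroxyl-directed trans-hydroalumination with aluminium on the methyl-bearing carbon, iodinolysis with retention) gives the (Z)-iodoalkene alcohol F2, and TBSOTf gives its silyl ether F3.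
- F3 is carried through the operations of steps 13 to 19: primary alcohol F4, aldehyde F5, β-hydroxy ester F6, triethylsilyl ether F7, aldol adduct F8, mesylate F9, enoate acetal F10 and iodo aldehyde F11.
- CrCl2 with catalytic NiCl2 in DMSO/THF at high dilution adds the vinylchromium to the aldehyde with retention of the Z olefin and gives the macrocyclic C3 alcohol F12. TBSOTf/2,6-lutidine converts F12 into 34.

**Step 18.** The one-pot aldol/elimination may give a mixture of olefin isomers, or may be eroded by retro-aldol cleavage or loss of the C9 silyloxy group.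

Fallback: a Horner–Wadsworth–Emmons olefination. It sets out from 24 and returns at 32.
- Pinnick oxidation gives the acid F13, and carbonyldiimidazole gives the imidazolide F14.
- F14 C-acylates the magnesium enolate of methyl 2-(dimethoxyphosphoryl)acetate (MgCl2, Et3N) to give the β-keto phosphonate F15.
- Zn(BH4)2 reduces F15 under chelation with O8 to the 8,9-anti β-hydroxy phosphonate F16, and TESCl gives F17.
- Olefination of F17 with 29 (LiCl, DBU, MeCN) gives 32.

**Step 25.** Acylation of the C8 hydroxyl, which is flanked by the branched C7 and the C9 triethylsilyloxy group, may stall with the α,α-disubstituted epoxy acid.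

Fallback: change the order of the two acylations. It sets out from 34 and returns at 43.
- PPTS/MeOH removes the C9 triethylsilyl group to give alcohol F18, and Ac2O/pyridine gives the acetate F19.
- DDQ frees the C8 hydroxyl to give F20.
- Yamaguchi esterification with 39 (through 40), now next to the smaller acetate and run without excess amine so that the acetate does not migrate, gives 43.

Further compounds
F1 | step 20 | but-2-ynyl alcohol (C6 OH, C5≡C4–CH3, C8/C9 acetal) | COc1ccc(C2OC[C@@H](O2)[C@@H](C(=C)CO[Si](C)(C)C(C)(C)C)[C@H](O)C#CC)cc1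
F2 | step 20 | (Z)-iodoalkene alcohol (C6 OH, C5H=C4(I)CH3, C6 cis to I) | COc1ccc(C2OC[C@@H](O2)[C@@H](C(=C)CO[Si](C)(C)C(C)(C)C)[C@H](O)/C=C(\I)C)cc1
F3 | step 20 | C6 TBS ether of F2 | COc1ccc(C2OC[C@@H](O2)[C@@H](C(=C)CO[Si](C)(C)C(C)(C)C)[C@H](O[Si](C)(C)C(C)(C)C)/C=C(\I)C)cc1
F4 | step 20 | C9 primary alcohol, C8 OPMB, vinyl iodide | OC[C@@H](OCc1ccc(OC)cc1)[C@@H](C(=C)CO[Si](C)(C)C(C)(C)C)[C@H](O[Si](C)(C)C(C)(C)C)/C=C(\I)C
F5 | step 20 | C9 aldehyde, vinyl iodide | O=C[C@@H](OCc1ccc(OC)cc1)[C@@H](C(=C)CO[Si](C)(C)C(C)(C)C)[C@H](O[Si](C)(C)C(C)(C)C)/C=C(\I)C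
F6 | step 20 | β-hydroxy ester, vinyl iodide | COC(=O)C[C@@H](O)[C@@H](OCc1ccc(OC)cc1)[C@@H](C(=C)CO[Si](C)(C)C(C)(C)C)[C@H](O[Si](C)(C)C(C)(C)C)/C=C(\I)C
F7 | step 20 | C9 TES ether of F6 | COC(=O)C[C@@H](O[Si](CC)(CC)CC)[C@@H](OCc1ccc(OC)cc1)[C@@H](C(=C)CO[Si](C)(C)C(C)(C)C)[C@H](O[Si](C)(C)C(C)(C)C)/C=C(\I)C
F8 | step 20 | aldol adduct of F7 with 29 | COC(=O)C(C(O)CC(OC)OC)[C@@H](O[Si](CC)(CC)CC)[C@@H](OCc1ccc(OC)cc1)[C@@H](C(=C)CO[Si](C)(C)C(C)(C)C)[C@H](O[Si](C)(C)C(C)(C)C)/C=C(\I)C
F9 | step 20 | C1 mesylate of F8 | COC(=O)C(C(CC(OC)OC)OS(C)(=O)=O)[C@@H](O[Si](CC)(CC)CC)[C@@H](OCc1ccc(OC)cc1)[C@@H](C(=C)CO[Si](C)(C)C(C)(C)C)[C@H](O[Si](C)(C)C(C)(C)C)/C=C(\I)C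
F10 | step 20 | enoate acetal, vinyl iodide | COC(OC)C/C=C(C(=O)OC)\[C@@H](O[Si](CC)(CC)CC)[C@@H](OCc1ccc(OC)cc1)[C@@H](C(=C)CO[Si](C)(C)C(C)(C)C)[C@H](O[Si](C)(C)C(C)(C)C)/C=C(\I)C
F11 | step 20 | iodo aldehyde | O=CC/C=C(C(=O)OC)\[C@@H](O[Si](CC)(CC)CC)[C@@H](OCc1ccc(OC)cc1)[C@@H](C(=C)CO[Si](C)(C)C(C)(C)C)[C@H](O[Si](C)(C)C(C)(C)C)/C=C(\I)C
F12 | step 20 | macrocyclic (3R) C3 alcohol | CC(C)(C)[Si](C)(C)O[C@H]1[C@H](C(=C)CO[Si](C)(C)C(C)(C)C)[C@H](OCc2ccc(OC)cc2)[C@H](O[Si](CC)(CC)CC)/C(C(=O)OC)=C\C[C@@H](O)/C(C)=C\1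
F13 | step 18 | C9 carboxylic acid | OC(=O)[C@@H](OCc1ccc(OC)cc1)[C@@H](C(=C)CO[Si](C)(C)C(C)(C)C)[C@H](O[Si](C)(C)C(C)(C)C)C=C=C
F14 | step 18 | acyl imidazolide of F13 | O=C(n1ccnc1)[C@@H](OCc1ccc(OC)cc1)[C@@H](C(=C)CO[Si](C)(C)C(C)(C)C)[C@H](O[Si](C)(C)C(C)(C)C)C=C=C
F15 | step 18 | β-keto phosphonate (C9 ketone, C10 bearing CO2Me and P(O)(OMe)2) | COC(=O)C(C(=O)[C@@H](OCc1ccc(OC)cc1)[C@@H](C(=C)CO[Si](C)(C)C(C)(C)C)[C@H](O[Si](C)(C)C(C)(C)C)C=C=C)P(=O)(OC)OC
F16 | step 18 | β-hydroxy phosphonate (C9 OH, 8,9-anti) | COC(=O)C([C@@H](O)[C@@H](OCc1ccc(OC)cc1)[C@@H](C(=C)CO[Si](C)(C)C(C)(C)C)[C@H](O[Si](C)(C)C(C)(C)C)C=C=C)P(=O)(OC)OC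
F17 | step 18 | C9 TES ether of F16 | COC(=O)C([C@@H](O[Si](CC)(CC)CC)[C@@H](OCc1ccc(OC)cc1)[C@@H](C(=C)CO[Si](C)(C)C(C)(C)C)[C@H](O[Si](C)(C)C(C)(C)C)C=C=C)P(=O)(OC)OC
F18 | step 25 | macrocycle with C9 OH and C8 OPMB | CC(C)(C)[Si](C)(C)O[C@H]1[C@H](C(=C)CO[Si](C)(C)C(C)(C)C)[C@H](OCc2ccc(OC)cc2)[C@H](O)/C(C(=O)OC)=C\C[C@@H](O[Si](C)(C)C(C)(C)C)/C(C)=C\1
F19 | step 25 | macrocycle with C9 OAc and C8 OPMB | CC(C)(C)[Si](C)(C)O[C@H]1[C@H](C(=C)CO[Si](C)(C)C(C)(C)C)[C@H](OCc2ccc(OC)cc2)[C@H](OC(C)=O)/C(C(=O)OC)=C\C[C@@H](O[Si](C)(C)C(C)(C)C)/C(C)=C\1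
F20 | step 25 | macrocycle with C9 OAc and C8 OH | CC(C)(C)[Si](C)(C)O[C@H]1[C@H](C(=C)CO[Si](C)(C)C(C)(C)C)[C@H](O)[C@H](OC(C)=O)/C(C(=O)OC)=C\C[C@@H](O[Si](C)(C)C(C)(C)C)/C(C)=C\1
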